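**The margin.** If each incoming ligand that enters a complex sends out one leaving ligand, if the scavenger takes one leaving ligand each, and if the protic impurity leaves the scavenger alone, then one number tells you which of the two should end first in the maple flask: the scavenger margin, the equivalents of scavenger charged minus the equivalents of incoming ligand charged, 0.200 equiv.

all flasks: starting complex 0.050 M
- maple: incoming ligand 1.3 equiv; scavenger 1.5 equiv; protic impurity 0.025 M; the very flask that is asked about, followed so far
- flask: incoming ligand 1.30 equiv; scavenger 1.50 equiv; protic impurity 0.0250 M; time 40 h

- maple (time / h: starting complex / %, complex with two exchanged / %): 1.00: 45, 3; 3.00: 20, 8; 5.00: 16, 8; 8.00: 9, 2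

(each reading ± 2 percentage points)

- the earlier runs do not show how much of incoming ligand is bound; that part of a forecast is a guess

- part of the starting complex that has reacted at 40 h
- share of the unused incoming ligand that is free and not bound as idle adduct, at 40 h

**First hour.** In the maple flask the starting complex reads a fall of 0.799 h⁻¹ up to 1.00 h, and by my reckoning each exchange raises [leaving ligand], which the scavenger then lowers again.

**The middle.** Between 3.00 h and 8.00 h the maple readings fall at 0.160 h⁻¹, slower than before, which I take for [incoming ligand] falling as the exchanges consume it.

**The end.** Since the maple flask holds less incoming ligand than scavenger, I take incoming ligand as the limiting reagent, so the scavenger should outlast it and keep 13.3 % of its charge. I guess that the idle adduct holds incoming ligand on a leaving ligand, so with the scavenger still present I commit to a free share close to 100 %. For the reacted part, the last reading leaves 9 % of starting complex at 8.00 h, and that is what remains to be gained.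

**The forecast.** The forecast gives 96 % reacted and 50 % free, saying “The bound fraction of ligand is not constrained by the data, so fr is essentially a guess”; on the free share my reckoning differs from it.

**The result.** The maple flask gives 96.0 % reacted, in agreement with the forecast, and >99.9 % free, above the forecast.

    starting complex + incoming ligand ⇌ leaving ligand + complex with one exchanged (K = 0.560, k = 0.00590 M⁻¹ s⁻¹)
    complex with one exchanged + incoming ligand ⇌ leaving ligand + complex with two exchanged (K = 25.0, k = 8.80 × 10⁻⁴ M⁻¹ s⁻¹)
    complex with two exchanged + incoming ligand ⇌ leaving ligand + complex with three exchanged (K = 2.40, k = 0.00940 M⁻¹ s⁻¹)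
    leaving ligand + incoming ligand ⇌ idle adduct, settled at all times (K = 52.0 M⁻¹)
    scavenger + leaving ligand → scavenged by-product (k = 0.0410 M⁻¹ s⁻¹)
    protic impurity + starting complex → quenched substrate (k = 5.20 × 10⁻⁴ M⁻¹ s⁻¹)

At 1.58 h the scavenger step alone has a half-life of 0.11 h for leaving ligand, whereas the forward exchange on the complex with one exchanged alone has 7.6 h for incoming ligand. At 40.0 h the maple flask holds [leaving ligand] of 5.13 × 10⁻⁶ M and [idle adduct] of 1.51 × 10⁻⁸ M, with 13.4 % of the scavenger left, where the margin gave 13.3 %.

**Second flask.** In the neighbour charged with 3.20 equiv of incoming ligand the margin is −1.70 equiv, negative, so the scavenger should end first. Computed, at 40.0 h that neighbour has 0 % of its scavenger, [leaving ligand] of 0.0183 M, [idle adduct] of 0.0219 M, and 51.2 % of its unused incoming ligand free.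

The earlier runs and the new flask were computed with constants of no real substance, noise included.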